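**Retrosynthetic overview**
- The target is cut at the C3–C1′ bond (chromone C3 to the B-ring carbon para to the free 4′-OH) and at O1–C2. This gives an o-hydroxyaryl enaminone, whose C3 is a native nucleophile, and the intact B-ring chromenol. The chromenol is used with reversed polarity as its aryloxy-λ3-iodane (a phenoxenium, i.e. a doubly vinylogous enolonium equivalent).
- The chromenol comes from 3-methoxycatechol and prenal: a C–C bond ortho to OH, then oxa-6π ring closure.
- The enaminone comes from 2,4-dihydroxyacetophenone and DMF dimethyl acetal.
- Ring order: the dimethylpyran ring forms first (step 1). The 4-pyranone C ring forms last, in the same flask as the key C–C bond. No protecting groups are used.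

Assumption: the SMILES has no stereocentre and the C3–C1′ axis carries only one ortho substituent, so it rotates freely; the target is achiral and there is no enantiomer to select.

**Step 1**
Reactants: 1 3-methoxybenzene-1,2-diol (3-methoxycatechol); 2 3-methylbut-2-enal (prenal)
Product: 4 7-methoxy-2,2-dimethyl-2H-chromen-8-ol, via (6Z)-2-hydroxy-3-methoxy-6-(3-methylbut-2-en-1-ylidene)cyclohexa-2,4-dien-1-one 3 (not isolated)
Conditions: 2 (1.5 equiv), pyridine, 140 °C (sealed tube), Ar, 16 h
Reagents that add atoms: none
Why: Crombie-type pyridine-mediated chromenylation, in which aldol-type C-alkylation occurs at C6 of 1 (the only free carbon ortho to a hydroxyl, and para to OMe, the same activation that lets 3-methoxyphenol give precocene I), loss of water gives o-quinone methide 3, and an irreversible oxa-6π electrocyclisation closes the pyran, so only one regioisomer can form and no stereocentre is created.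

**Step 2**
Reactants: 5 1-(2,4-dihydroxyphenyl)ethan-1-one (2,4-dihydroxyacetophenone)
Product: 6 (2E)-1-(2,4-dihydroxyphenyl)-3-(dimethylamino)prop-2-en-1-one
Conditions: DMF-DMA (2 equiv), toluene, 80 °C, 3 h
Reagents that add atoms: N,N-dimethylformamide dimethyl acetal, COC(OC)N(C)C
Why: Amide-acetal condensation (enaminone synthesis), in which the methyl ketone enolate adds to the alkoxyiminium ion from DMF-DMA and loses methanol to give the conjugated, thermodynamically preferred E-enaminone, while 80 °C and limited reagent hold back O-methylation of the 4-OH.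

**Step 3**
Reactants: 4 7-methoxy-2,2-dimethyl-2H-chromen-8-ol; 6 (2E)-1-(2,4-dihydroxyphenyl)-3-(dimethylamino)prop-2-en-1-one
Product: 9 7-hydroxy-3-(8-hydroxy-7-methoxy-2,2-dimethyl-2H-chromen-5-yl)-4H-chromen-4-one (target), via acetoxy[(7-methoxy-2,2-dimethyl-2H-chromen-8-yl)oxy](phenyl)-λ3-iodane 7 (not isolated), via 2-(dimethylamino)-7-hydroxy-3-(8-hydroxy-7-methoxy-2,2-dimethyl-2H-chromen-5-yl)chroman-4-one 8 (not isolated)
Conditions: 6 (1.5 equiv), PhI(OAc)2 (1.05 equiv, added over 30 min), HFIP–CH2Cl2 1:1, 0 °C to rt
Reagents that add atoms: none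
Why: Proposed new method: the electron-rich 2,6-dioxygenated phenol 4 exchanges onto PhI(OAc)2 within minutes in HFIP, faster than the chromene alkene, the acyl-deactivated resorcinol or the enaminone carbon of 6 are oxidised, giving 7, a phenoxenium (doubly vinylogous enolonium) equivalent whose only unsubstituted electrophilic carbon is C5, para to oxygen; the α-carbon of 6, by far the best π-nucleophile present, attacks there with loss of PhI and acetate, tautomerisation restores the phenol, the 2-OH closes onto the iminium carbon to give 8 (a diastereomer mixture whose two centres are erased), and loss of HNMe2 gives the chromone, so two natively nucleophilic carbons are joined and 9 carries no stereocentre; the closest known reaction types are the hypervalent-iodine oxidative para cross-coupling of phenols with π-nucleophiles in HFIP (Kita type) and the electrophile-triggered chromone annulation of o-hydroxyaryl enaminones.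

**Compound list**
1 | 3-methoxybenzene-1,2-diol | COc1cccc(O)c1O | starting material
2 | 3-methylbut-2-enal | CC(C)=CC=O | starting material
3 | (6Z)-2-hydroxy-3-methoxy-6-(3-methylbut-2-en-1-ylidene)cyclohexa-2,4-dien-1-one (not isolated) | O=C1C(O)=C(OC)C=C/C1=C/C=C(C)C | intermediate
4 | 7-methoxy-2,2-dimethyl-2H-chromen-8-ol | COc1ccc2C=CC(C)(C)Oc2c1O | intermediate
5 | 1-(2,4-dihydroxyphenyl)ethan-1-one | CC(=O)c1ccc(O)cc1O | starting material
6 | (2E)-1-(2,4-dihydroxyphenyl)-3-(dimethylamino)prop-2-en-1-one | CN(C)/C=C/C(=O)c1ccc(O)cc1O | intermediate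
7 | acetoxy[(7-methoxy-2,2-dimethyl-2H-chromen-8-yl)oxy](phenyl)-λ3-iodane (not isolated) | CC(=O)OI(c1ccccc1)Oc1c(OC)ccc2C=CC(C)(C)Oc12 | intermediate
8 | 2-(dimethylamino)-7-hydroxy-3-(8-hydroxy-7-methoxy-2,2-dimethyl-2H-chromen-5-yl)chroman-4-one (diastereomer mixture, not isolated) | CN(C)C1Oc2cc(O)ccc2C(=O)C1c1cc(OC)c(O)c2OC(C)(C)C=Cc12 | intermediate
9 | 7-hydroxy-3-(8-hydroxy-7-methoxy-2,2-dimethyl-2H-chromen-5-yl)-4H-chromen-4-one (achiral) | COc1cc(-c2coc3cc(O)ccc3c2=O)c2c(c1O)OC(C)(C)C=C2 | target

**Total step count:** 3. **Longest linear sequence:** 2 (1 → 4 → 9, or 5 → 6 → 9).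

**Steps most likely to fail, most risky first**

**Step 3.**
- Risks: the oxidant may attack the enaminone or over-oxidise 9. The phenoxenium may also dimerise para–para, or shed the tertiary allylic pyran carbon.
- The fallback sets out from 1 and 6 and comes back to the route at 9.
- Compound 1 is oxidised with Ag2O in Et2O at 0 °C to 3-methoxycyclohexa-3,5-diene-1,2-dione F1. This is an isolable reversed-polarity form of the B ring, so no oxidant ever meets 6.
- F1 is added to 6 in AcOH–CH2Cl2. The enaminone carbon adds at C5 of the quinone, the enone β-carbon that the methoxy group does not deactivate.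
- Rearomatisation and chromone closure with loss of the amine give 3-(3,4-dihydroxy-5-methoxyphenyl)-7-hydroxy-4H-chromen-4-one F2.
- The pyran ring is then closed last with 2 under the conditions of step 1 to give 9. C2′ is the only free carbon ortho to a B-ring hydroxyl, and the A ring is deactivated by the C4 carbonyl.

**Step 1.**
- Risks: a catechol is a less proven partner than a resorcinol. Prenal self-condensation or slow C-alkylation may keep the yield low.
- The fallback sets out from 1 and comes back at 4.
- Friedel–Crafts acylation and oxa-Michael closure with 3-methylbut-2-enoic acid are run in methanesulfonic acid (solvent and catalyst) at 70 °C. Acylation occurs ortho to OH and para to OMe, giving 8-hydroxy-7-methoxy-2,2-dimethylchroman-4-one F3.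
- NaBH4 in MeOH reduces F3 to racemic 7-methoxy-2,2-dimethylchromane-4,8-diol F4.
- Catalytic p-TsOH in toluene at 80 °C dehydrates F4 to 4, which erases the carbinol centre.

**Step 2.**
- Risks: DMF-DMA can O-methylate the acidic 4-OH, or the product can cyclise prematurely.
- The fallback sets out from 5 and comes back at 6.
- Compound 5 is treated with triethyl orthoformate and 70% HClO4, followed by hot-water hydrolysis of the pyrylium salt. This gives 7-hydroxy-4H-chromen-4-one F5 without any methylating agent.
- Conjugate addition of dimethylamine at C2 (40% aqueous Me2NH, EtOH, 50 °C) opens the pyranone ring to the E-enaminone 6.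

**Further compounds**
F1 | step 3 | 3-methoxycyclohexa-3,5-diene-1,2-dione | COC1=CC=CC(=O)C1=O
F2 | step 3 | 3-(3,4-dihydroxy-5-methoxyphenyl)-7-hydroxy-4H-chromen-4-one | COc1cc(cc(O)c1O)-c1coc2cc(O)ccc2c1=O
F3 | step 1 | 8-hydroxy-7-methoxy-2,2-dimethylchroman-4-one | COc1ccc2C(=O)CC(C)(C)Oc2c1O
F4 | step 1 | 7-methoxy-2,2-dimethylchromane-4,8-diol (racemic) | COc1ccc2C(O)CC(C)(C)Oc2c1O
F5 | step 2 | 7-hydroxy-4H-chromen-4-one | O=c1ccoc2cc(O)ccc12
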